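**Assumption:** compounds 1, 2, 5, 10 and 15 are catalogue items (single enantiomers where chiral), and MAD [MeAl(BHT)2] is used as a toluene stock solution made beforehand from AlMe3 and 2 equiv of BHT.

## Retrosynthetic overview

1. The target comes from global hydrogenolysis of a tri-O-benzyl ether; the hindered aryl ester C–O bond is made just before by Pd alkoxycarbonylation of an aryl iodide with methyl (S)-3-hydroxybutanoate.
2. The terminal (S)-3-hydroxybutanoate comes from acetylketene O-acylation followed by Ru–(S)-BINAP hydrogenation.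
3. Key C–O bond (arylpropanol oxygen to the acyl carbon of the dihydroxybutanoate unit): a single, chelation-gated insertion of an (S)-4-(benzyloxymethyl)-β-lactone into the aluminium alkoxide of the arylpropanol (new step), which also unmasks the 3-OH.
4. The arylpropanol comes from an aryl Grignard reagent and (R)-propylene oxide; the β-lactone comes from carbonylation of (S)-benzyl glycidyl ether.
5. Rings: no ring of the target is built (the arene is bought); the only ring formed is the transient β-lactone, made in step 2 and opened in step 3.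

## Route

Step 1
Reactants: 1 1-bromo-3,5-bis(benzyloxy)benzene; 2 (R)-propylene oxide
Product: 4 (2R)-1-[3,5-bis(benzyloxy)phenyl]propan-2-ol, via aryl Grignard reagent 3 (not isolated)
Conditions: Mg, THF, 50 °C; then CuI (10 mol %), 2 (1.3 equiv), −30 → 0 °C; then H2O
Reagents that add atoms: none
Why: Cu(I)-catalysed SN2 opening of a terminal epoxide by an aryl Grignard reagent at the unsubstituted carbon; the stereocentre of 2 is not touched, so (R)-2 gives (R)-4.

Step 2
Reactants: 5 (S)-benzyl glycidyl ether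
Product: 6 (4S)-4-[(benzyloxy)methyl]oxetan-2-one
Conditions: [(salph)Al(THF)2][Co(CO)4] (1 mol %), CO (60 bar), DME, 50 °C
Reagents that add atoms: carbon monoxide, [C-]#[O+]
Why: Lewis acid/cobaltate ring-expansion carbonylation of an epoxide: [Co(CO)4]− attacks the unsubstituted CH2, CO inserts and the alkoxide closes the β-lactone, so the C–O bond at the stereocentre is never broken and it stays (S).

Step 3
Reactants: 4 (2R)-1-[3,5-bis(benzyloxy)phenyl]propan-2-ol; 6 (4S)-4-[(benzyloxy)methyl]oxetan-2-one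
Product: 9 (2R)-1-[3,5-bis(benzyloxy)phenyl]propan-2-yl (3S)-4-(benzyloxy)-3-hydroxybutanoate, via bis(aryloxy)aluminium alkoxide of the arylpropanol 7 (not isolated), via chelated aluminium alkoxide of the product 8 (not isolated)
Conditions: MAD (1.0 equiv), toluene, 0 °C → rt (–CH4); then 6 (1.05 equiv), −20 °C → rt; aq. Rochelle salt
Reagents that add atoms: none
Why: Proposed new method: chelation-gated single insertion of a β-lactone into a stoichiometric monomeric bis(aryloxy)aluminium alkoxide, in which 4 and MAD give three-coordinate (ArO)2Al–OR 7, which binds the lactone C=O, transfers its alkoxide to the acyl carbon and opens the strained ring by acyl–oxygen cleavage (both stereocentres untouched), after which the new alkoxide is locked as the four-coordinate O,O-chelate 8 between two BHT ligands, leaving no free site for a second lactone and no free alcohol for exchange, so addition stops at one unit; the closest known reaction types are the coordination–insertion initiation step of aluminium-alkoxide ring-opening polymerisation of β-lactones, lanthanide-alkoxide alcoholysis of β-lactones and Weinreb-type Me2Al–X opening of lactones.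

Step 4
Reactants: 9 (2R)-1-[3,5-bis(benzyloxy)phenyl]propan-2-yl (3S)-4-(benzyloxy)-3-hydroxybutanoate; 10 2,2,6-trimethyl-4H-1,3-dioxin-4-one
Product: 12 (2S)-1-(benzyloxy)-4-{[(2R)-1-[3,5-bis(benzyloxy)phenyl]propan-2-yl]oxy}-4-oxobutan-2-yl 3-oxobutanoate, via acetylketene 11 (not isolated)
Conditions: 10 (1.5 equiv), toluene, 110 °C (–acetone)
Reagents that add atoms: none
Why: Acylketene trapping (acetoacetylation with the diketene–acetone adduct): thermal retro-hetero-Diels–Alder of 10 gives 11, which the secondary OH of 9 captures under neutral conditions, so the β-acyloxy ester cannot eliminate and no stereocentre is affected.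

Step 5
Reactants: 12 the acetoacetate from step 4
Product: 13 (2S)-1-(benzyloxy)-4-{[(2R)-1-[3,5-bis(benzyloxy)phenyl]propan-2-yl]oxy}-4-oxobutan-2-yl (3S)-3-hydroxybutanoate
Conditions: RuCl2[(S)-BINAP](dmf)n (1 mol %), H2 (50 bar), EtOH–CH2Cl2 (1:1), 50 °C
Reagents that add atoms: none
Why: Noyori asymmetric hydrogenation of a β-keto ester: the Ru–(S)-BINAP keto-ester chelate sets the new carbinol as (S) under catalyst control, while benzyl ethers, esters and the existing stereocentres are inert.

Step 6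
Reactants: 13 the hydroxy diester from step 5
Product: 14 (2S)-1-(benzyloxy)-4-{[(2R)-1-[3,5-bis(benzyloxy)-2-iodophenyl]propan-2-yl]oxy}-4-oxobutan-2-yl (3S)-3-hydroxybutanoate
Conditions: NIS (1.05 equiv), TFA (20 mol %), MeCN, 0 °C → rt, dark
Reagents that add atoms: N-iodosuccinimide, O=C1CCC(=O)N1I
Why: Electrophilic aromatic iodination (SEAr) at the position ortho to the side chain and para to one OBn, which is the most accessible activated site because the position between the two OBn groups is flanked twice.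

Step 7
Reactants: 14 the aryl iodide from step 6; 15 methyl (S)-3-hydroxybutanoate
Product: 16 methyl (3S)-3-({2,4-bis(benzyloxy)-6-[(2R)-2-({(3S)-4-(benzyloxy)-3-[(3S)-3-hydroxybutanoyloxy]butanoyl}oxy)propyl]benzoyl}oxy)butanoate
Conditions: Pd(OAc)2 (5 mol %), Xantphos (7.5 mol %), CO (5 bar), i-Pr2NEt (2 equiv), 15 (10 equiv), toluene, 80 °C
Reagents that add atoms: carbon monoxide, [C-]#[O+]
Why: Pd-catalysed alkoxycarbonylation of an aryl iodide (oxidative addition, CO insertion, alcoholysis of the aroyl–Pd by 15) makes the hindered aryl ester C–O bond with retention at the carbinol carbon of 15, and the tenfold excess of 15 outcompetes the single free secondary OH of 14.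

Step 8
Reactants: 16 tri-O-benzyl derivative of the target
Product: 17 target
Conditions: H2 (1 atm), 10 % Pd/C, EtOAc, rt
Reagents that add atoms: none
Why: Hydrogenolysis of the three benzyl ethers under neutral conditions leaves the four esters and four stereocentres untouched and avoids a 1,2-acyl shift to the freed primary OH.

## Compound list

1 | 1-bromo-3,5-bis(benzyloxy)benzene | Brc1cc(OCc2ccccc2)cc(OCc2ccccc2)c1 | starting material
2 | (R)-propylene oxide [(2R)-2-methyloxirane] | C[C@@H]1CO1 | starting material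
3 | [3,5-bis(benzyloxy)phenyl]magnesium bromide | Br[Mg]c1cc(OCc2ccccc2)cc(OCc2ccccc2)c1 | intermediate (not isolated)
4 | (2R)-1-[3,5-bis(benzyloxy)phenyl]propan-2-ol | c1c(OCc2ccccc2)cc(OCc2ccccc2)cc1C[C@@H](C)O | intermediate
5 | (S)-benzyl glycidyl ether [(2S)-2-[(benzyloxy)methyl]oxirane] | C(OCc1ccccc1)[C@@H]1CO1 | starting material
6 | (4S)-4-[(benzyloxy)methyl]oxetan-2-one | O=C1C[C@@H](COCc2ccccc2)O1 | intermediate
7 | bis(2,6-di-tert-butyl-4-methylphenoxy)aluminium (2R)-1-[3,5-bis(benzyloxy)phenyl]propan-2-olate | c1c(OCc2ccccc2)cc(OCc2ccccc2)cc1C[C@@H](C)O[Al](Oc1c(C(C)(C)C)cc(C)cc1C(C)(C)C)Oc1c(C(C)(C)C)cc(C)cc1C(C)(C)C | intermediate (not isolated)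
8 | bis(2,6-di-tert-butyl-4-methylphenoxy)aluminium alkoxide of 9 (O,O-chelate through the ester carbonyl) | c1c(OCc2ccccc2)cc(OCc2ccccc2)cc1C[C@@H](C)OC(=O)C[C@@H](COCc1ccccc1)O[Al](Oc1c(C(C)(C)C)cc(C)cc1C(C)(C)C)Oc1c(C(C)(C)C)cc(C)cc1C(C)(C)C | intermediate (not isolated)
9 | (2R)-1-[3,5-bis(benzyloxy)phenyl]propan-2-yl (3S)-4-(benzyloxy)-3-hydroxybutanoate | c1c(OCc2ccccc2)cc(OCc2ccccc2)cc1C[C@@H](C)OC(=O)C[C@@H](COCc1ccccc1)O | intermediate
10 | 2,2,6-trimethyl-4H-1,3-dioxin-4-one | CC1=CC(=O)OC(C)(C)O1 | starting material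
11 | acetylketene | CC(=O)C=C=O | intermediate (not isolated)
12 | (2S)-1-(benzyloxy)-4-{[(2R)-1-[3,5-bis(benzyloxy)phenyl]propan-2-yl]oxy}-4-oxobutan-2-yl 3-oxobutanoate | c1c(OCc2ccccc2)cc(OCc2ccccc2)cc1C[C@@H](C)OC(=O)C[C@@H](COCc1ccccc1)OC(=O)CC(C)=O | intermediate
13 | (2S)-1-(benzyloxy)-4-{[(2R)-1-[3,5-bis(benzyloxy)phenyl]propan-2-yl]oxy}-4-oxobutan-2-yl (3S)-3-hydroxybutanoate | c1c(OCc2ccccc2)cc(OCc2ccccc2)cc1C[C@@H](C)OC(=O)C[C@@H](COCc1ccccc1)OC(=O)C[C@H](C)O | intermediate
14 | (2S)-1-(benzyloxy)-4-{[(2R)-1-[3,5-bis(benzyloxy)-2-iodophenyl]propan-2-yl]oxy}-4-oxobutan-2-yl (3S)-3-hydroxybutanoate | Ic1c(OCc2ccccc2)cc(OCc2ccccc2)cc1C[C@@H](C)OC(=O)C[C@@H](COCc1ccccc1)OC(=O)C[C@H](C)O | intermediate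
15 | methyl (S)-3-hydroxybutanoate | COC(=O)C[C@H](C)O | starting material
16 | tri-O-benzyl derivative of the target (name as in step 7) | COC(=O)C[C@H](C)OC(=O)c1c(OCc2ccccc2)cc(OCc2ccccc2)cc1C[C@@H](C)OC(=O)C[C@@H](COCc1ccccc1)OC(=O)C[C@H](C)O | intermediate
17 | target | COC(=O)C[C@H](C)OC(=O)c1c(O)cc(O)cc1C[C@@H](C)OC(=O)C[C@@H](CO)OC(=O)C[C@H](C)O | target

## Step count and risks

Total step count: 8. Longest linear sequence: 7 (steps 1, 3, 4, 5, 6, 7, 8); step 2 is a one-step side branch.

**Step 3 (proposed new step).** Risks: slow Al–Me protonolysis by the secondary alcohol, Lewis-acid ionisation of the lactone, or a second insertion. The fallback uses known chemistry, sets out from 4 and comes back at 9. Benzyloxyacetyl chloride and Meldrum's acid (pyridine, CH2Cl2, 0 °C) give 5-[2-(benzyloxy)-1-hydroxyethylidene]-2,2-dimethyl-1,3-dioxane-4,6-dione F1. Heating it with 4 in toluene at 90 °C traps the derived acylketene as (2R)-1-[3,5-bis(benzyloxy)phenyl]propan-2-yl 4-(benzyloxy)-3-oxobutanoate F2. Noyori hydrogenation of this β-keto ester with Ru–(R)-BINAP (H2 50 bar, EtOH–CH2Cl2, 50–80 °C) gives 9. The (R)-ligand gives the (3S) descriptor here because CH2OBn outranks CH2CO2R.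

**Step 7.** Risks: slow alcoholysis of the di-ortho-substituted aroyl–Pd by a secondary alcohol, amine-induced β-elimination of the acyloxy esters, or capture by the free OH of 14. The fallback replaces acyl substitution by carboxylate alkylation, sets out from 13 and comes back at 17.
- Benzyl chloroformate (pyridine, DMAP, CH2Cl2, 0 °C) converts 13 into its benzyl carbonate, (2S)-1-(benzyloxy)-4-{[(2R)-1-[3,5-bis(benzyloxy)phenyl]propan-2-yl]oxy}-4-oxobutan-2-yl (3S)-3-{[(benzyloxy)carbonyl]oxy}butanoate F6.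
- Vilsmeier–Haack formylation (POCl3, DMF, 0 °C → rt; aq. NaOAc) gives the 2-formyl derivative of this carbonate F7.
- Pinnick oxidation (NaClO2, NaH2PO4, 2-methyl-2-butene, t-BuOH–H2O) gives the corresponding 2-carboxylic acid F8.
- Mitsunobu esterification with methyl (R)-3-hydroxybutanoate (PPh3, DIAD, toluene, 0 °C) forms the aryl ester by SN2 with inversion to (S), giving the O-benzyloxycarbonyl derivative of 16 F9.
- Hydrogenolysis (H2, Pd/C, EtOAc) removes the three benzyl ethers and the benzyl carbonate together and gives 17.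

**Step 5.** Risks: slow or incomplete hydrogenation of a bulky substrate with many Lewis-basic sites, or ester exchange with the alcohol co-solvent. The fallback brings in the stereocentre ready-made, sets out from 9 (by-passing 12) and comes back at 13. Silylation of 15 (TBSCl, imidazole, DMF) gives methyl (3S)-3-[(tert-butyldimethylsilyl)oxy]butanoate F3. Saponification (LiOH, THF–H2O, 0 °C) gives (3S)-3-[(tert-butyldimethylsilyl)oxy]butanoic acid F4. Steglich esterification of 9 with this acid (EDC·HCl, DMAP, CH2Cl2, 0 °C) gives the O-tert-butyldimethylsilyl ether of 13 F5. HF·pyridine (THF, 0 °C) then gives 13.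

## Further compounds

F1 | step 3 | 5-[2-(benzyloxy)-1-hydroxyethylidene]-2,2-dimethyl-1,3-dioxane-4,6-dione | CC1(C)OC(=O)C(=C(O)COCc2ccccc2)C(=O)O1
F2 | step 3 | (2R)-1-[3,5-bis(benzyloxy)phenyl]propan-2-yl 4-(benzyloxy)-3-oxobutanoate | c1c(OCc2ccccc2)cc(OCc2ccccc2)cc1C[C@@H](C)OC(=O)CC(=O)COCc1ccccc1
F3 | step 5 | methyl (3S)-3-[(tert-butyldimethylsilyl)oxy]butanoate | COC(=O)C[C@H](C)O[Si](C)(C)C(C)(C)C
F4 | step 5 | (3S)-3-[(tert-butyldimethylsilyl)oxy]butanoic acid | OC(=O)C[C@H](C)O[Si](C)(C)C(C)(C)C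
F5 | step 5 | O-tert-butyldimethylsilyl ether of 13 | c1c(OCc2ccccc2)cc(OCc2ccccc2)cc1C[C@@H](C)OC(=O)C[C@@H](COCc1ccccc1)OC(=O)C[C@H](C)O[Si](C)(C)C(C)(C)C
F6 | step 7 | benzyl carbonate of 13 | c1c(OCc2ccccc2)cc(OCc2ccccc2)cc1C[C@@H](C)OC(=O)C[C@@H](COCc1ccccc1)OC(=O)C[C@H](C)OC(=O)OCc1ccccc1
F7 | step 7 | 2-formyl derivative of the benzyl carbonate of 13 | O=Cc1c(OCc2ccccc2)cc(OCc2ccccc2)cc1C[C@@H](C)OC(=O)C[C@@H](COCc1ccccc1)OC(=O)C[C@H](C)OC(=O)OCc1ccccc1
F8 | step 7 | 2-carboxylic acid derived from the benzyl carbonate of 13 | OC(=O)c1c(OCc2ccccc2)cc(OCc2ccccc2)cc1C[C@@H](C)OC(=O)C[C@@H](COCc1ccccc1)OC(=O)C[C@H](C)OC(=O)OCc1ccccc1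
F9 | step 7 | O-benzyloxycarbonyl derivative of 16 | COC(=O)C[C@H](C)OC(=O)c1c(OCc2ccccc2)cc(OCc2ccccc2)cc1C[C@@H](C)OC(=O)C[C@@H](COCc1ccccc1)OC(=O)C[C@H](C)OC(=O)OCc1ccccc1
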